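The target is a (2S,3R)-flavanone (unit 1: rings A, C, B; unprimed atoms) bonded through C3 to C8'' of a (2R,3R)-dihydroflavonol (unit 2: rings A'', C'', B''). The end game is hydrogenolysis of eight benzyl ethers, oxidation of the benzylic C4''–OH of a cis-3'',4''-diol, and OsO4 dihydroxylation of a 2''-aryl-2H-chromene anti to its aryl group.
The route rests on this feature of unit 2: C4'' sits on C4a'', the ring carbon ortho to the O1''-bearing C8a'' (the place of the formyl carbon in a salicylaldehyde), and C2''–C3'' carries the catechol ring and a trans OH (a styrene oxidised at both alkene carbons). C3''–C4'' and O1''–C2'' of ring C'' are therefore cut to a flavanone-substituted salicylaldehyde and an (E)-styrylboronic acid.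
The salicylaldehyde comes from ortho-formylation of the ring-A'' phenol. Ring C of unit 1 (C2–C3 and O1–C2) comes from Knoevenagel/oxa-Michael condensation of a 2-hydroxydeoxybenzoin with 3,4-bis(benzyloxy)benzaldehyde, trans under equilibrium control, followed by resolution.
The deoxybenzoin comes from alkaline opening of an isoflavone, whose C3–C8'' bond is made by Suzuki–Miyaura coupling of a 3-iodochromone with a boronate prepared from 3,5-bis(benzyloxy)phenol by ortho-bromination.
Ring order: the benzene rings A, A'', B, B'' are bought; a chromone ring is built and opened again (it masks the ring-A phenol); then ring C of unit 1; then ring C'' of unit 2.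

Key step: step 13

Remark: the three flavanones made before the resolution are racemic 2,3-trans compounds and are drawn as the (2S,3R) enantiomer that is kept; the three starting materials are taken as purchasable.

Step 1
Reactants: 1 3,5-bis(benzyloxy)phenol
Product: 2 2-bromo-3,5-bis(benzyloxy)phenol
Conditions: NBS (1.0 equiv), i-Pr2NH (0.1 equiv), CH2Cl2, −78 to 0 °C
Reagents that add atoms: N-bromosuccinimide, O=C1CCC(=O)N1Br
Why: Amine-mediated ortho-selective electrophilic bromination of a phenol, in which the hydrogen-bonded N-bromoamine delivers bromine next to the OH; C2 (between OH and one benzyloxy group) is also less crowded than C4 (between two), and this bromine fixes the carbon that becomes C8'' beside the future ring oxygen, the symmetrical 4-bromo isomer and any dibromide being removed by chromatography.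

Step 2
Reactants: 2 2-bromo-3,5-bis(benzyloxy)phenol
Product: 3 1,5-bis(benzyloxy)-2-bromo-3-(methoxymethoxy)benzene
Conditions: MOMCl, i-Pr2NEt, CH2Cl2, 0 °C to rt
Reagents that add atoms: chloromethyl methyl ether, COCCl
Why: Base-mediated O-alkylation (Williamson type) turns the phenol, the future O1'', into a MOM acetal that withstands butyllithium, aqueous base and piperidine and can later be removed without loss of benzyl ethers.

Step 3
Reactants: 3 1,5-bis(benzyloxy)-2-bromo-3-(methoxymethoxy)benzene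
Product: 5 2-[2,4-bis(benzyloxy)-6-(methoxymethoxy)phenyl]-4,4,5,5-tetramethyl-1,3,2-dioxaborolane, via aryllithium 4 (not isolated)
Conditions: n-BuLi, THF, −78 °C; then i-PrOBpin, −78 °C to rt
Reagents that add atoms: 2-isopropoxy-4,4,5,5-tetramethyl-1,3,2-dioxaborolane, CC(C)OB1OC(C)(C)C(C)(C)O1
Why: Bromine–lithium exchange is fast at −78 °C, and the aryllithium, held between two coordinating oxygen groups, is trapped by the borate ester to give the pinacol boronate (lithiation–borylation).

Step 4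
Reactants: 6 1-[2-hydroxy-4,6-bis(benzyloxy)phenyl]ethanone
Product: 8 5,7-bis(benzyloxy)-3-iodo-4H-chromen-4-one, via enaminone 7 (not isolated)
Conditions: DMF-DMA, toluene, 100 °C; then I2, CHCl3, rt
Reagents that add atoms: N,N-dimethylformamide dimethyl acetal, COC(OC)N(C)C; iodine, II
Why: Condensation of the methyl ketone with the amide acetal gives the enaminone, and iodination of its alpha carbon triggers attack of the phenol oxygen on the iminium carbon with loss of dimethylamine (iodine-induced enaminone cyclisation), which gives the 3-iodochromone and masks the ring-A phenol as the pyranone oxygen.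

Step 5
Reactants: 5 2-[2,4-bis(benzyloxy)-6-(methoxymethoxy)phenyl]-4,4,5,5-tetramethyl-1,3,2-dioxaborolane; 8 5,7-bis(benzyloxy)-3-iodo-4H-chromen-4-one
Product: 9 5,7-bis(benzyloxy)-3-[2,4-bis(benzyloxy)-6-(methoxymethoxy)phenyl]-4H-chromen-4-one
Conditions: Pd(OAc)2 (5 mol%), SPhos (10 mol%), K3PO4, toluene/H2O, 90 °C
Reagents that add atoms: none
Why: Suzuki–Miyaura coupling of the reactive vinylogous-ester iodide with the di-ortho-substituted arylboronate, for which the bulky biarylphosphine is an established ligand, forms the C3–C8'' bond between the two phloroglucinol-derived rings.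

Step 6
Reactants: 9 5,7-bis(benzyloxy)-3-[2,4-bis(benzyloxy)-6-(methoxymethoxy)phenyl]-4H-chromen-4-one
Product: 10 1-[2-hydroxy-4,6-bis(benzyloxy)phenyl]-2-[2,4-bis(benzyloxy)-6-(methoxymethoxy)phenyl]ethanone
Conditions: KOH (aq.), EtOH, reflux
Reagents that add atoms: none
Why: Hydroxide adds to C2 of the isoflavone, the pyranone opens and the beta-keto aldehyde loses formate by retro-Claisen cleavage (the classical alkaline degradation of isoflavones to deoxybenzoins), which frees the ring-A phenol while the ring-A'' phenol stays protected.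

Step 7
Reactants: 10 1-[2-hydroxy-4,6-bis(benzyloxy)phenyl]-2-[2,4-bis(benzyloxy)-6-(methoxymethoxy)phenyl]ethanone; 11 3,4-bis(benzyloxy)benzaldehyde
Product: 13 rac-(2S,3R)-5,7-bis(benzyloxy)-2-[3,4-bis(benzyloxy)phenyl]-3-[2,4-bis(benzyloxy)-6-(methoxymethoxy)phenyl]chroman-4-one (2,3-trans), via alpha-aryl chalcone 12 (not isolated)
Conditions: piperidine (1 equiv), toluene, Dean–Stark, reflux
Reagents that add atoms: none
Why: Piperidine-mediated Knoevenagel condensation at the activated methylene followed by intramolecular oxa-Michael addition of the ring-A phenol is the established route from 2-hydroxydeoxybenzoins and aryl aldehydes to 2,3-diarylchroman-4-ones; ring closure is reversible, so the 2,3-trans isomer with both aryl groups equatorial should form under equilibrium control, necessarily as the racemate.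

Step 8
Reactants: 13 rac-(2S,3R)-5,7-bis(benzyloxy)-2-[3,4-bis(benzyloxy)phenyl]-3-[2,4-bis(benzyloxy)-6-(methoxymethoxy)phenyl]chroman-4-one
Product: 14 rac-(2S,3R)-5,7-bis(benzyloxy)-2-[3,4-bis(benzyloxy)phenyl]-3-[2-hydroxy-4,6-bis(benzyloxy)phenyl]chroman-4-one
Conditions: HCl (2 M aq.), THF/MeOH, 45 °C
Reagents that add atoms: none
Why: Acid-catalysed acetal cleavage removes the MOM group and frees the ring-A'' phenol, while the benzyl ethers and the flavanone, whose deactivated 5,7-dialkoxyaryl ketone resists attack by the new phenol, should survive these mild conditions.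

Step 9
Reactants: 14 rac-(2S,3R)-5,7-bis(benzyloxy)-2-[3,4-bis(benzyloxy)phenyl]-3-[2-hydroxy-4,6-bis(benzyloxy)phenyl]chroman-4-one
Product: 15 rac-3-[(2S,3R)-5,7-bis(benzyloxy)-2-(3,4-bis(benzyloxy)phenyl)-4-oxochroman-3-yl]-2-hydroxy-4,6-bis(benzyloxy)benzaldehyde
Conditions: MgCl2, Et3N, (CH2O)n, MeCN, 80 °C
Reagents that add atoms: paraformaldehyde (as formaldehyde), C=O
Why: Casnati–Skattebøl ortho-formylation, in which the magnesium phenoxide binds formaldehyde and delivers it to the only free ortho position and a second formaldehyde oxidises the benzylic alkoxide by hydride transfer, so the formyl group should enter between the OH and the neighbouring benzyloxy group and not at the position between the two benzyloxy groups.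

Step 10
Reactants: 15 rac-3-[(2S,3R)-5,7-bis(benzyloxy)-2-(3,4-bis(benzyloxy)phenyl)-4-oxochroman-3-yl]-2-hydroxy-4,6-bis(benzyloxy)benzaldehyde
Product: 16 3-[(2S,3R)-5,7-bis(benzyloxy)-2-(3,4-bis(benzyloxy)phenyl)-4-oxochroman-3-yl]-2-hydroxy-4,6-bis(benzyloxy)benzaldehyde (single enantiomer)
Conditions: preparative SFC, amylose tris(3,5-dimethylphenylcarbamate) phase, CO2/i-PrOH
Reagents that add atoms: none
Why: Resolution of enantiomers by chromatography on a chiral stationary phase (no bond is made or broken) is used because C2 and C3 arise under equilibrium control where no catalyst can favour one antipode; it is placed after the hot, basic steps 7 and 9, the (2S,3R) antipode is to be assigned from the Cotton effects of the flavanone chromophore, and the unwanted antipode can be racemised with piperidine through the reversible oxa-Michael closure and recycled.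

Step 11
Reactants: 11 3,4-bis(benzyloxy)benzaldehyde
Product: 17 1,2-bis(benzyloxy)-4-ethynylbenzene
Conditions: dimethyl (1-diazo-2-oxopropyl)phosphonate, K2CO3, MeOH, rt
Reagents that add atoms: dimethyl (1-diazo-2-oxopropyl)phosphonate, COP(=O)(OC)C(=[N+]=[N-])C(C)=O
Why: Ohira–Bestmann (Seyferth–Gilbert) homologation, in which the diazophosphonate anion adds to the aldehyde and the diazoalkene loses N2 with a 1,2-hydride shift, gives the terminal alkyne under mild base.

Step 12
Reactants: 17 1,2-bis(benzyloxy)-4-ethynylbenzene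
Product: 19 (E)-2-[3,4-bis(benzyloxy)phenyl]ethenylboronic acid, via catechol boronate 18 (not isolated)
Conditions: catecholborane, THF, 70 °C; then H2O, rt
Reagents that add atoms: catecholborane, B1Oc2ccccc2O1; water, O
Why: Syn, anti-Markovnikov hydroboration of the terminal alkyne puts boron on the terminal carbon and sets the (E)-alkene, and water cleaves the catechol ester to the boronic acid.

Step 13
Reactants: 16 3-[(2S,3R)-5,7-bis(benzyloxy)-2-(3,4-bis(benzyloxy)phenyl)-4-oxochroman-3-yl]-2-hydroxy-4,6-bis(benzyloxy)benzaldehyde; 19 (E)-2-[3,4-bis(benzyloxy)phenyl]ethenylboronic acid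
Product: 22 (2S,3R)-5,7-bis(benzyloxy)-2-[3,4-bis(benzyloxy)phenyl]-3-{(2S)-5,7-bis(benzyloxy)-2-[3,4-bis(benzyloxy)phenyl]-2H-chromen-8-yl}chroman-4-one, via allylic amine 20 (not isolated), via ortho-quinone methide 21 (not isolated)
Conditions: Bn2NH (0.4 equiv), 1,4-dioxane, 80 °C, dark; chromatographic separation of the C2'' epimers
Reagents that add atoms: none
Why: The aldehyde of 16 condenses with Bn2NH to an iminium ion while 19 binds the neighbouring phenol oxygen, and the tetracoordinate boronate hands its (E)-styryl group to the iminium carbon from within (C3''–C4'' bond, allylic amine 20); on warming the amine is expelled again, so it turns over, and leaves the vinyl ortho-quinone methide 21. Ring C'' then closes by thermal disrotatory oxa-6π electrocyclisation of 21, which forms O1''–C2'' and restores the aromatic ring A''. The closest known reaction is the secondary-amine-promoted condensation of salicylaldehydes with alkenylboronic acids to 2-substituted 2H-chromenes (Petasis borono-Mannich step, amine loss, ring closure). C2'' is created in the closure of the planar, amine-free 21, so a chiral amine or diol acting in the boronate-transfer step cannot set it; the only control element is the (2S,3R)-flavanone on C8'', next to the bond-forming oxygen, whose induction is of unproven sense and size, so the two C2'' epimers (diastereomers) are to be separated by chromatography, here or after step 14, and the unwanted one re-equilibrated by irradiation through the same quinone methide. The step needs chemoselection for the aldehyde over the C4 ketone, secured because only the aldehyde has a free ortho phenol to carry the boronate and the 5,7-dialkoxyaryl ketone is hindered and deactivated, and it needs the flavanone to keep its configuration, for which a weakly basic amine in substoichiometric amount and an aprotic solvent are chosen.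

Step 14
Reactants: 22 (2S,3R)-5,7-bis(benzyloxy)-2-[3,4-bis(benzyloxy)phenyl]-3-{(2S)-5,7-bis(benzyloxy)-2-[3,4-bis(benzyloxy)phenyl]-2H-chromen-8-yl}chroman-4-one
Product: 23 (2S,3R)-5,7-bis(benzyloxy)-2-[3,4-bis(benzyloxy)phenyl]-3-{(2R,3S,4S)-5,7-bis(benzyloxy)-2-[3,4-bis(benzyloxy)phenyl]-3,4-dihydroxychroman-8-yl}chroman-4-one
Conditions: OsO4 (5 mol%), NMO, acetone/THF/H2O, rt
Reagents that add atoms: osmium tetroxide (catalytic carrier of both oxygen atoms), O=[Os](=O)(=O)=O; N-methylmorpholine N-oxide, C[N+]1([O-])CCOCC1; water, O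
Why: Catalytic Upjohn syn-dihydroxylation, in which OsO4 adds to the C3''=C4'' bond from the face opposite the C2'' aryl group, sets C3'' (OH trans to the aryl group) and C4'' (OH cis to the C3'' OH).

Step 15
Reactants: 23 (2S,3R)-5,7-bis(benzyloxy)-2-[3,4-bis(benzyloxy)phenyl]-3-{(2R,3S,4S)-5,7-bis(benzyloxy)-2-[3,4-bis(benzyloxy)phenyl]-3,4-dihydroxychroman-8-yl}chroman-4-one
Product: 24 (2R,3R)-5,7-bis(benzyloxy)-2-[3,4-bis(benzyloxy)phenyl]-8-{(2S,3R)-5,7-bis(benzyloxy)-2-[3,4-bis(benzyloxy)phenyl]-4-oxochroman-3-yl}-3-hydroxychroman-4-one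
Conditions: DDQ (1.2 equiv), 1,4-dioxane, rt
Reagents that add atoms: none
Why: DDQ dehydrogenation of an electron-rich benzylic alcohol: hydride is abstracted from the carbinol C4''–H, which is benzylic to the ring with ortho and para oxygen donors, so only this alcohol should be oxidised to the aryl ketone while the non-benzylic C3'' OH is untouched, and DDQ does not cleave the cis-glycol as MnO2 can; C2'' and C3'' keep their trans arrangement.

Step 16
Reactants: 24 (2R,3R)-5,7-bis(benzyloxy)-2-[3,4-bis(benzyloxy)phenyl]-8-{(2S,3R)-5,7-bis(benzyloxy)-2-[3,4-bis(benzyloxy)phenyl]-4-oxochroman-3-yl}-3-hydroxychroman-4-one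
Product: 25 (2R,3R)-2-(3,4-dihydroxyphenyl)-8-[(2S,3R)-2-(3,4-dihydroxyphenyl)-5,7-dihydroxy-4-oxochroman-3-yl]-3,5,7-trihydroxychroman-4-one (EANPDB:THYM_00006)
Conditions: H2 (1 atm), Pd(OH)2 on carbon, THF/MeOH, rt
Reagents that add atoms: none
Why: Catalytic hydrogenolysis cleaves all eight benzyl–oxygen bonds under neutral conditions, and the hydrogen-bonded aryl ketones, the ring C–O bonds and the four stereocentres are expected to survive at room temperature if the reaction is stopped at full debenzylation.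

Compound list
1 | 3,5-bis(benzyloxy)phenol | Oc1cc(OCc2ccccc2)cc(OCc2ccccc2)c1 | starting material
2 | 2-bromo-3,5-bis(benzyloxy)phenol | Oc1cc(OCc2ccccc2)cc(OCc2ccccc2)c1Br | intermediate
3 | 1,5-bis(benzyloxy)-2-bromo-3-(methoxymethoxy)benzene | COCOc1cc(OCc2ccccc2)cc(OCc2ccccc2)c1Br | intermediate
4 | [2,4-bis(benzyloxy)-6-(methoxymethoxy)phenyl]lithium | [Li]c1c(OCOC)cc(OCc2ccccc2)cc1OCc1ccccc1 | intermediate (not isolated)
5 | 2-[2,4-bis(benzyloxy)-6-(methoxymethoxy)phenyl]-4,4,5,5-tetramethyl-1,3,2-dioxaborolane | COCOc1cc(OCc2ccccc2)cc(OCc2ccccc2)c1B1OC(C)(C)C(C)(C)O1 | intermediate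
6 | 1-[2-hydroxy-4,6-bis(benzyloxy)phenyl]ethanone | CC(=O)c1c(O)cc(OCc2ccccc2)cc1OCc1ccccc1 | starting material
7 | (E)-3-(dimethylamino)-1-[2-hydroxy-4,6-bis(benzyloxy)phenyl]prop-2-en-1-one | CN(C)/C=C/C(=O)c1c(O)cc(OCc2ccccc2)cc1OCc1ccccc1 | intermediate (not isolated)
8 | 5,7-bis(benzyloxy)-3-iodo-4H-chromen-4-one | O=c1c(I)coc2cc(OCc3ccccc3)cc(OCc3ccccc3)c12 | intermediate
9 | 5,7-bis(benzyloxy)-3-[2,4-bis(benzyloxy)-6-(methoxymethoxy)phenyl]-4H-chromen-4-one | O=c1c(-c2c(OCOC)cc(OCc3ccccc3)cc2OCc2ccccc2)coc2cc(OCc3ccccc3)cc(OCc3ccccc3)c12 | intermediate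
10 | 1-[2-hydroxy-4,6-bis(benzyloxy)phenyl]-2-[2,4-bis(benzyloxy)-6-(methoxymethoxy)phenyl]ethanone | O=C(Cc1c(OCOC)cc(OCc2ccccc2)cc1OCc1ccccc1)c1c(O)cc(OCc2ccccc2)cc1OCc1ccccc1 | intermediate
11 | 3,4-bis(benzyloxy)benzaldehyde | O=Cc1ccc(OCc2ccccc2)c(OCc2ccccc2)c1 | starting material
12 | 1-[2-hydroxy-4,6-bis(benzyloxy)phenyl]-2-[2,4-bis(benzyloxy)-6-(methoxymethoxy)phenyl]-3-[3,4-bis(benzyloxy)phenyl]prop-2-en-1-one (alkene geometry open) | O=C(C(=Cc1ccc(OCc2ccccc2)c(OCc2ccccc2)c1)c1c(OCOC)cc(OCc2ccccc2)cc1OCc1ccccc1)c1c(O)cc(OCc2ccccc2)cc1OCc1ccccc1 | intermediate (not isolated)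
13 | rac-(2S,3R)-5,7-bis(benzyloxy)-2-[3,4-bis(benzyloxy)phenyl]-3-[2,4-bis(benzyloxy)-6-(methoxymethoxy)phenyl]chroman-4-one (racemate; (2S,3R) enantiomer drawn) | O=C1c2c(OCc3ccccc3)cc(OCc3ccccc3)cc2O[C@H](c2ccc(OCc3ccccc3)c(OCc3ccccc3)c2)[C@H]1c1c(OCOC)cc(OCc2ccccc2)cc1OCc1ccccc1 | intermediate
14 | rac-(2S,3R)-5,7-bis(benzyloxy)-2-[3,4-bis(benzyloxy)phenyl]-3-[2-hydroxy-4,6-bis(benzyloxy)phenyl]chroman-4-one (racemate; (2S,3R) enantiomer drawn) | O=C1c2c(OCc3ccccc3)cc(OCc3ccccc3)cc2O[C@H](c2ccc(OCc3ccccc3)c(OCc3ccccc3)c2)[C@H]1c1c(O)cc(OCc2ccccc2)cc1OCc1ccccc1 | intermediate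
15 | rac-3-[(2S,3R)-5,7-bis(benzyloxy)-2-(3,4-bis(benzyloxy)phenyl)-4-oxochroman-3-yl]-2-hydroxy-4,6-bis(benzyloxy)benzaldehyde (racemate; (2S,3R) enantiomer drawn) | O=C1c2c(OCc3ccccc3)cc(OCc3ccccc3)cc2O[C@H](c2ccc(OCc3ccccc3)c(OCc3ccccc3)c2)[C@H]1c1c(OCc3ccccc3)cc(OCc3ccccc3)c(C=O)c1O | intermediate
16 | 3-[(2S,3R)-5,7-bis(benzyloxy)-2-(3,4-bis(benzyloxy)phenyl)-4-oxochroman-3-yl]-2-hydroxy-4,6-bis(benzyloxy)benzaldehyde (single enantiomer) | O=C1c2c(OCc3ccccc3)cc(OCc3ccccc3)cc2O[C@H](c2ccc(OCc3ccccc3)c(OCc3ccccc3)c2)[C@H]1c1c(OCc3ccccc3)cc(OCc3ccccc3)c(C=O)c1O | intermediate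
17 | 1,2-bis(benzyloxy)-4-ethynylbenzene | C#Cc1ccc(OCc2ccccc2)c(OCc2ccccc2)c1 | intermediate
18 | 2-[(E)-2-(3,4-bis(benzyloxy)phenyl)ethenyl]-1,3,2-benzodioxaborole | B1(/C=C/c2ccc(OCc3ccccc3)c(OCc3ccccc3)c2)Oc2ccccc2O1 | intermediate (not isolated)
19 | (E)-2-[3,4-bis(benzyloxy)phenyl]ethenylboronic acid | OB(O)/C=C/c1ccc(OCc2ccccc2)c(OCc2ccccc2)c1 | intermediate
20 | (2S,3R)-3-{3-[(E)-1-(dibenzylamino)-3-(3,4-bis(benzyloxy)phenyl)prop-2-enyl]-2-hydroxy-4,6-bis(benzyloxy)phenyl}-5,7-bis(benzyloxy)-2-[3,4-bis(benzyloxy)phenyl]chroman-4-one (amine-bearing carbon unassigned) | O=C1c2c(OCc3ccccc3)cc(OCc3ccccc3)cc2O[C@H](c2ccc(OCc3ccccc3)c(OCc3ccccc3)c2)[C@H]1c1c(OCc2ccccc2)cc(OCc2ccccc2)c(C(/C=C/c2ccc(OCc3ccccc3)c(OCc3ccccc3)c2)N(Cc2ccccc2)Cc2ccccc2)c1O | intermediate (not isolated)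
21 | (2S,3R)-5,7-bis(benzyloxy)-2-[3,4-bis(benzyloxy)phenyl]-3-{2,4-bis(benzyloxy)-5-[(E)-3-(3,4-bis(benzyloxy)phenyl)prop-2-enylidene]-6-oxocyclohexa-1,3-dien-1-yl}chroman-4-one (exocyclic alkene geometry open) | O=C1c2c(OCc3ccccc3)cc(OCc3ccccc3)cc2O[C@H](c2ccc(OCc3ccccc3)c(OCc3ccccc3)c2)[C@H]1C1=C(OCc2ccccc2)C=C(OCc2ccccc2)C(=C/C=C/c2ccc(OCc3ccccc3)c(OCc3ccccc3)c2)C1=O | intermediate (not isolated)
22 | (2S,3R)-5,7-bis(benzyloxy)-2-[3,4-bis(benzyloxy)phenyl]-3-{(2S)-5,7-bis(benzyloxy)-2-[3,4-bis(benzyloxy)phenyl]-2H-chromen-8-yl}chroman-4-one | O=C1c2c(OCc3ccccc3)cc(OCc3ccccc3)cc2O[C@H](c2ccc(OCc3ccccc3)c(OCc3ccccc3)c2)[C@H]1c1c(OCc3ccccc3)cc(OCc3ccccc3)c2c1O[C@H](c1ccc(OCc3ccccc3)c(OCc3ccccc3)c1)C=C2 | intermediate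
23 | (2S,3R)-5,7-bis(benzyloxy)-2-[3,4-bis(benzyloxy)phenyl]-3-{(2R,3S,4S)-5,7-bis(benzyloxy)-2-[3,4-bis(benzyloxy)phenyl]-3,4-dihydroxychroman-8-yl}chroman-4-one | O=C1c2c(OCc3ccccc3)cc(OCc3ccccc3)cc2O[C@H](c2ccc(OCc3ccccc3)c(OCc3ccccc3)c2)[C@H]1c1c(OCc3ccccc3)cc(OCc3ccccc3)c2c1O[C@H](c1ccc(OCc3ccccc3)c(OCc3ccccc3)c1)[C@@H](O)[C@H]2O | intermediate
24 | (2R,3R)-5,7-bis(benzyloxy)-2-[3,4-bis(benzyloxy)phenyl]-8-{(2S,3R)-5,7-bis(benzyloxy)-2-[3,4-bis(benzyloxy)phenyl]-4-oxochroman-3-yl}-3-hydroxychroman-4-one | O=C1c2c(OCc3ccccc3)cc(OCc3ccccc3)cc2O[C@H](c2ccc(OCc3ccccc3)c(OCc3ccccc3)c2)[C@H]1c1c(OCc3ccccc3)cc(OCc3ccccc3)c2c1O[C@H](c1ccc(OCc3ccccc3)c(OCc3ccccc3)c1)[C@@H](O)C2=O | intermediate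
25 | (2R,3R)-2-(3,4-dihydroxyphenyl)-8-[(2S,3R)-2-(3,4-dihydroxyphenyl)-5,7-dihydroxy-4-oxochroman-3-yl]-3,5,7-trihydroxychroman-4-one | O=C1c2c(O)cc(O)cc2O[C@H](c2ccc(O)c(O)c2)[C@H]1c1c(O)cc(O)c2c1O[C@H](c1ccc(O)c(O)c1)[C@@H](O)C2=O | target

Total step count: 16. Longest linear sequence: 13 steps (1, 2, 3, 5, 6, 7, 8, 9, 10, 13, 14, 15, 16).

Steps most likely to fail

Step 13. The boronate transfer may not start at an aldehyde that is flanked by two oxygen-bearing carbons and deactivated by three donor groups, the amine may open the flavanone ring by retro-oxa-Michael reaction and scramble C2/C3, and the ring closure may show little facial preference. The fallback sets out from 16 and 11 and comes back at 22 without amine or boron. Aldehyde 11 is converted by Takai iodo-olefination (CrCl2, CHI3, THF) into 1,2-bis(benzyloxy)-4-[(E)-2-iodoethenyl]benzene F1. Nozaki–Hiyama–Kishi addition of F1 (CrCl2 in excess, NiCl2 cat., DMF/THF) to the aldehyde of 16, which leaves the ketone alone, gives the allylic alcohol (2S,3R)-3-{3-[(E)-1-hydroxy-3-(3,4-bis(benzyloxy)phenyl)prop-2-enyl]-2-hydroxy-4,6-bis(benzyloxy)phenyl}-5,7-bis(benzyloxy)-2-[3,4-bis(benzyloxy)phenyl]chroman-4-one F2. PPTS (cat.) in CH2Cl2 then dehydrates F2 to the same quinone methide 21, which closes to 22 (the classical closure of 2-hydroxycinnamyl alcohols to flav-3-enes). The C2'' epimers are separated as in the main route.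

Step 15. Chemoselection may be lost through hydride abstraction at other benzylic C–H bonds, further dehydrogenation of the ketol to the flavonol, or incomplete discrimination between the two hydroxyl groups. The fallback sets out from 23 and comes back at 24 by differentiating the hydroxyls first. TESOTf and 2,6-lutidine at −78 °C should silylate the less hindered equatorial C3'' OH (the C4'' OH is pseudo-axial and peri to a benzyloxy group) to give the 3''-O-triethylsilyl ether of 23 F3. Dess–Martin periodinane with NaHCO3 oxidises the remaining C4'' OH to the 3''-O-triethylsilyl ether of 24 F4, and HF·pyridine in THF at 0 °C removes the silyl group to give 24.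

Step 7. The condensation may stall because the methylene sits between a twisted aryl ketone and a 2,6-disubstituted aryl ring, so that aldol or Mannich intermediates accumulate or revert. The fallback sets out from isoflavone 9 and comes back at 13 by forming the C2–aryl bond instead of C2–C3. [3,4-Bis(benzyloxy)phenyl]magnesium bromide F5 (from purchased 4-bromo-1,2-bis(benzyloxy)benzene and Mg in THF) adds to C2 of 9 under copper catalysis (CuBr·SMe2, TMSCl, THF, −40 °C) to give the silyl enol ether 5,7-bis(benzyloxy)-2-[3,4-bis(benzyloxy)phenyl]-3-[2,4-bis(benzyloxy)-6-(methoxymethoxy)phenyl]-4-(trimethylsilyloxy)-2H-chromene F6. TBAF/AcOH cleaves F6 to the ketone, and a catalytic amount of piperidine equilibrates C3 to the trans isomer 13.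

Further compounds
F1 | step 13 | 1,2-bis(benzyloxy)-4-[(E)-2-iodoethenyl]benzene | I/C=C/c1ccc(OCc2ccccc2)c(OCc2ccccc2)c1
F2 | step 13 | (2S,3R)-3-{3-[(E)-1-hydroxy-3-(3,4-bis(benzyloxy)phenyl)prop-2-enyl]-2-hydroxy-4,6-bis(benzyloxy)phenyl}-5,7-bis(benzyloxy)-2-[3,4-bis(benzyloxy)phenyl]chroman-4-one (carbinol carbon unassigned) | O=C1c2c(OCc3ccccc3)cc(OCc3ccccc3)cc2O[C@H](c2ccc(OCc3ccccc3)c(OCc3ccccc3)c2)[C@H]1c1c(OCc2ccccc2)cc(OCc2ccccc2)c(C(O)/C=C/c2ccc(OCc3ccccc3)c(OCc3ccccc3)c2)c1O
F3 | step 15 | 3''-O-triethylsilyl ether of 23 | O=C1c2c(OCc3ccccc3)cc(OCc3ccccc3)cc2O[C@H](c2ccc(OCc3ccccc3)c(OCc3ccccc3)c2)[C@H]1c1c(OCc3ccccc3)cc(OCc3ccccc3)c2c1O[C@H](c1ccc(OCc3ccccc3)c(OCc3ccccc3)c1)[C@@H](O[Si](CC)(CC)CC)[C@H]2O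
F4 | step 15 | 3''-O-triethylsilyl ether of 24 | O=C1c2c(OCc3ccccc3)cc(OCc3ccccc3)cc2O[C@H](c2ccc(OCc3ccccc3)c(OCc3ccccc3)c2)[C@H]1c1c(OCc3ccccc3)cc(OCc3ccccc3)c2c1O[C@H](c1ccc(OCc3ccccc3)c(OCc3ccccc3)c1)[C@@H](O[Si](CC)(CC)CC)C2=O
F5 | step 7 | [3,4-bis(benzyloxy)phenyl]magnesium bromide | Br[Mg]c1ccc(OCc2ccccc2)c(OCc2ccccc2)c1
F6 | step 7 | 5,7-bis(benzyloxy)-2-[3,4-bis(benzyloxy)phenyl]-3-[2,4-bis(benzyloxy)-6-(methoxymethoxy)phenyl]-4-(trimethylsilyloxy)-2H-chromene (racemic) | C[Si](C)(C)OC1=C(c2c(OCOC)cc(OCc3ccccc3)cc2OCc2ccccc2)C(c2ccc(OCc3ccccc3)c(OCc3ccccc3)c2)Oc2cc(OCc3ccccc3)cc(OCc3ccccc3)c12
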